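The geranyl chain is cut between the benzylic C1'' on C6 of ring A and the olefinic C2''. The (E)-C2''=C3'' alkene with its C3'' methyl group is the retron of a syn-methylalumination of a terminal alkyne. The key step therefore turns 6-methylhept-5-en-1-yne into an (E)-alkenylalane and couples it under Ni(0) with a 6-chloromethyl flavanone: one operation makes the C3''–CH3 bond, the E geometry and the C1''–C2'' bond. The precursor, (2S)-6-(chloromethyl)-5-hydroxy-7,3',4'-tris(silyloxy)flavanone, comes from (2S)-eriodictyol by an ortho-hydroxymethylation tethered through boron to the chelated 5-OH; C6 is the only free position next to O5.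

Key step: step 5

Assumption: natural (2S)-(−)-eriodictyol is taken as a commercial single enantiomer and supplies the C2 stereocentre; all later steps avoid bases strong enough to open the pyranone ring. TBS = tert-butyldimethylsilyl.

Step 1
Reactants: 1 (2S)-eriodictyol
Product: 2 (2S)-5-hydroxy-7,3',4'-tris(tert-butyldimethylsilyloxy)flavanone
Conditions: TBSCl (3.3 equiv), imidazole, DMF, 0 °C to rt
Reagents that add atoms: tert-butyldimethylsilyl chloride, CC(C)(C)[Si](C)(C)Cl
Why: Imidazole-mediated silyl ether formation should take the phenols at O7, O3' and O4' but not the 5-OH, which is hydrogen-bonded to the C4 carbonyl and too weakly nucleophilic for TBSCl, and the weak base should not open the pyranone ring, so C2 stays S.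

Step 2
Reactants: 2 (2S)-5-hydroxy-7,3',4'-tris(tert-butyldimethylsilyloxy)flavanone
Product: 4 (2S)-5-hydroxy-6-(hydroxymethyl)-7,3',4'-tris(tert-butyldimethylsilyloxy)flavanone, via cyclic phenylboronate 3 (not isolated)
Conditions: PhB(OH)2, (CH2O)n, EtCO2H (cat.), toluene, 4 Å MS, 85 °C; then propane-1,3-diol, rt
Reagents that add atoms: paraformaldehyde (formaldehyde), C=O; phenylboronic acid, OB(O)c1ccccc1 (its atoms stay only in intermediate 3)
Why: Nagata ortho-hydroxymethylation: the phenylboronate formed at O5 should deliver formaldehyde intramolecularly to the only free ortho carbon, C6 (C8 has no free OH beside it), giving cyclic boronate 3, which boronate transesterification with propane-1,3-diol opens to the salicyl alcohol.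

Step 3
Reactants: 4 (2S)-5-hydroxy-6-(hydroxymethyl)-7,3',4'-tris(tert-butyldimethylsilyloxy)flavanone
Product: 5 (2S)-6-(chloromethyl)-5-hydroxy-7,3',4'-tris(tert-butyldimethylsilyloxy)flavanone
Conditions: SOCl2 (1.1 equiv), CH2Cl2, −20 to 0 °C; volatiles removed cold, crude used at once
Reagents that add atoms: thionyl chloride, O=S(Cl)Cl
Why: Chlorodehydroxylation of the electron-rich benzylic alcohol through its chlorosulfite should be fast at low temperature, while the chelated 5-OH, the aryl silyl ethers and the ketone should not react with SOCl2.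

Step 4
Reactants: 6 5-bromo-2-methylpent-2-ene
Product: 7 6-methylhept-5-en-1-yne
Conditions: HC≡CLi·H2NCH2CH2NH2, DMSO, 10 °C to rt
Reagents that add atoms: lithium acetylide–ethylenediamine complex, [Li]C#C.NCCN
Why: SN2 alkylation of lithium acetylide by a primary homoallylic bromide is a standard terminal-alkyne synthesis, and the trisubstituted alkene is inert.

Step 5
Reactants: 7 6-methylhept-5-en-1-yne; 5 (2S)-6-(chloromethyl)-5-hydroxy-7,3',4'-tris(tert-butyldimethylsilyloxy)flavanone
Product: 10 (2S)-6-[(2E)-3,7-dimethylocta-2,6-dien-1-yl]-5-hydroxy-7,3',4'-tris(tert-butyldimethylsilyloxy)flavanone, via (E)-alkenyldimethylalane 8 (not isolated), via dimethylaluminium phenoxide 9 (not isolated)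
Conditions: (i) 7 (2 equiv), Me3Al, Cp2ZrCl2 (cat.), ClCH2CH2Cl, 0 °C to rt, then volatiles removed in vacuo, THF; (ii) 5, Me3Al (1.0 equiv), THF, −78 °C; (iii) 8 added to 9, NiCl2(PPh3)2/n-BuLi (5 mol% Ni(0)), −20 to 0 °C; aq. Rochelle salt
Reagents that add atoms: trimethylaluminium, C[Al](C)C
Why: Cp2ZrCl2-catalysed syn-methylalumination of the terminal alkyne of 7 (Negishi carboalumination) places CH3 on the internal carbon (future C3'') and AlMe2 on the terminal carbon (future C2'') on the same side, giving (E)-alkenylalane 8; Ni(0) then inserts into the benzylic C1''–Cl bond of 9, the alkenyl group is transmetalated from aluminium, and reductive elimination forms the C1''–C2'' bond with retention of olefin geometry. The closest known reaction type is the one-pot carboalumination/Ni-catalysed coupling of alkenylalanes with chloromethyl arenes and chloromethyl quinones used to attach polyprenyl chains. No ring is closed and no stereocentre is created; the 2''E geometry is controlled by the syn addition and the stereoretentive coupling. The step needs regioselective carbometalation (secured by the terminal alkyne; the remote trisubstituted alkene of 7 is inert) and reaction at C–Cl rather than at the C4 ketone (secured by stripping free Me3Al, low temperature and the poorly electrophilic, triply oxygen-donor-substituted aryl ketone). The acidic 5-OH is spent beforehand as aluminium phenoxide 9 so that it cannot protonate 8, and should 9 ionise to an ortho-quinone methide, 1,4-addition of 8 would form the same bond. The medium is non-basic, so the C2 centre should not be opened to the chalcone.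

Step 6
Reactants: 10 (2S)-6-[(2E)-3,7-dimethylocta-2,6-dien-1-yl]-5-hydroxy-7,3',4'-tris(tert-butyldimethylsilyloxy)flavanone
Product: 11 nymphaeol A
Conditions: HF·pyridine, pyridine, THF, 0 °C to rt
Reagents that add atoms: none
Why: Fluoride-driven cleavage of the three aryl silyl ethers (desilylation) in a pyridine-buffered medium should be neither acidic enough to cyclise the geranyl chain onto O5 or O7 nor basic enough to open the flavanone ring, so the 2S centre and the 2''E alkene are retained.

Compound list
1 | (2S)-eriodictyol, (2S)-2-(3,4-dihydroxyphenyl)-5,7-dihydroxychroman-4-one | Oc1cc2c(c(O)c1)C(=O)C[C@@H](c1ccc(O)c(O)c1)O2 | starting material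
2 | (2S)-5-hydroxy-7,3',4'-tris(tert-butyldimethylsilyloxy)flavanone | CC(C)(C)[Si](C)(C)Oc1cc2c(c(O)c1)C(=O)C[C@@H](c1ccc(O[Si](C)(C)C(C)(C)C)c(O[Si](C)(C)C(C)(C)C)c1)O2 | intermediate
3 | cyclic phenylboronate of 4: 2-phenyl-4H-1,3,2-dioxaborin ring (O5–B(Ph)–O–CH2–C6) fused to ring A of 2, 2S | C1OB(c2ccccc2)Oc2c1c(O[Si](C)(C)C(C)(C)C)cc3c2C(=O)C[C@@H](c2ccc(O[Si](C)(C)C(C)(C)C)c(O[Si](C)(C)C(C)(C)C)c2)O3 | intermediate (not isolated)
4 | (2S)-5-hydroxy-6-(hydroxymethyl)-7,3',4'-tris(tert-butyldimethylsilyloxy)flavanone | OCc1c(O[Si](C)(C)C(C)(C)C)cc2c(c1O)C(=O)C[C@@H](c1ccc(O[Si](C)(C)C(C)(C)C)c(O[Si](C)(C)C(C)(C)C)c1)O2 | intermediate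
5 | (2S)-6-(chloromethyl)-5-hydroxy-7,3',4'-tris(tert-butyldimethylsilyloxy)flavanone | ClCc1c(O[Si](C)(C)C(C)(C)C)cc2c(c1O)C(=O)C[C@@H](c1ccc(O[Si](C)(C)C(C)(C)C)c(O[Si](C)(C)C(C)(C)C)c1)O2 | intermediate
6 | 5-bromo-2-methylpent-2-ene | CC(C)=CCCBr | starting material
7 | 6-methylhept-5-en-1-yne | CC(C)=CCCC#C | intermediate
8 | (E)-(2,6-dimethylhepta-1,5-dien-1-yl)dimethylalane | CC(C)=CCC/C(C)=C/[Al](C)C | intermediate (not isolated)
9 | dimethylaluminium 5-phenoxide of 5 | ClCc1c(O[Si](C)(C)C(C)(C)C)cc2c(c1O[Al](C)C)C(=O)C[C@@H](c1ccc(O[Si](C)(C)C(C)(C)C)c(O[Si](C)(C)C(C)(C)C)c1)O2 | intermediate (not isolated)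
10 | (2S)-6-[(2E)-3,7-dimethylocta-2,6-dien-1-yl]-5-hydroxy-7,3',4'-tris(tert-butyldimethylsilyloxy)flavanone | CC(C)=CCC/C(C)=C/Cc1c(O[Si](C)(C)C(C)(C)C)cc2c(c1O)C(=O)C[C@@H](c1ccc(O[Si](C)(C)C(C)(C)C)c(O[Si](C)(C)C(C)(C)C)c1)O2 | intermediate
11 | nymphaeol A, (2S)-6-geranyl-5,7,3',4'-tetrahydroxyflavanone | CC(C)=CCC/C(C)=C/Cc1c(O)cc2c(c1O)C(=O)C[C@@H](c1ccc(O)c(O)c1)O2 | target

Total step count: 6. Longest linear sequence: 5 steps (1, 2, 3, 5, 6).

Steps most likely to fail

Step 2. The boron may be held in a chelate with the C4 carbonyl so that formaldehyde transfer to C6 stalls. The hours at 85 °C with a carboxylic acid may also erode C2 by reversible ring opening or loosen the 7-O-silyl ether. The fallback sets out from 2 and delivers the carbon from O5 by a low-temperature sigmatropic shift instead of a boron tether. Gassman ortho-alkylation (Me2S, N-chlorosuccinimide, CH2Cl2, −40 °C, then Et3N) forms the aryloxysulfonium ylide at O5, whose [2,3]-shift can only reach C6 and should give (2S)-5-hydroxy-6-[(methylsulfanyl)methyl]-7,3',4'-tris(tert-butyldimethylsilyloxy)flavanone F1. Chlorinolysis of this benzylic sulfide with SO2Cl2 (CH2Cl2, −78 °C) should then give the chloride, and the route is rejoined at 5.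

Step 5. The alane may add to the C4 ketone or transfer methyl instead of alkenyl, and Lewis-acid-induced ionisation of the benzylic chloride may outrun nickel insertion; a minor regioisomer from the carbometalation would also be carried through. The fallback sets out from 7 and 5 and replaces the in-situ alane by an isolable, non-Lewis-acidic boron partner. Copper-catalysed syn-methylboration of 7 (B2pin2, MeI, CuCl/Xantphos, NaOt-Bu, THF) should give (E)-2-(2,6-dimethylhepta-1,5-dien-1-yl)-4,4,5,5-tetramethyl-1,3,2-dioxaborolane F2, which can be purified free of regioisomer. Suzuki–Miyaura coupling of F2 with 5 (Pd(dppf)Cl2, K3PO4, THF/H2O, rt, short reaction time) forms the same C1''–C2'' bond and comes back to the route at 10.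

Step 3. The chloride beside the free 5-OH may ionise to an ortho-quinone methide during concentration and self-condense, and the HCl set free may loosen silyl ethers. The fallback sets out from 4 and blocks O5 before any leaving group is present. Silylation with TBSOTf/2,6-lutidine (CH2Cl2, 0 °C) should give (2S)-6-[(tert-butyldimethylsilyloxy)methyl]-5,7,3',4'-tetrakis(tert-butyldimethylsilyloxy)flavanone F3. Ph3PBr2 (CH2Cl2, 0 °C) converts the benzylic silyl ether, but not the aryl silyl ethers, directly into (2S)-6-(bromomethyl)-5,7,3',4'-tetrakis(tert-butyldimethylsilyloxy)flavanone F4. Coupling of F4 with alane 8 under the nickel conditions of step 5, without the Me3Al capping, should give (2S)-6-geranyl-5,7,3',4'-tetrakis(tert-butyldimethylsilyloxy)flavanone F5, and the conditions of step 6 bring this to the target, so the route is rejoined at 11.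

Further compounds
F1 | step 2 | (2S)-5-hydroxy-6-[(methylsulfanyl)methyl]-7,3',4'-tris(tert-butyldimethylsilyloxy)flavanone | CSCc1c(O[Si](C)(C)C(C)(C)C)cc2c(c1O)C(=O)C[C@@H](c1ccc(O[Si](C)(C)C(C)(C)C)c(O[Si](C)(C)C(C)(C)C)c1)O2
F2 | step 5 | (E)-2-(2,6-dimethylhepta-1,5-dien-1-yl)-4,4,5,5-tetramethyl-1,3,2-dioxaborolane | CC(C)=CCC/C(C)=C/B1OC(C)(C)C(C)(C)O1
F3 | step 3 | (2S)-6-[(tert-butyldimethylsilyloxy)methyl]-5,7,3',4'-tetrakis(tert-butyldimethylsilyloxy)flavanone | CC(C)(C)[Si](C)(C)OCc1c(O[Si](C)(C)C(C)(C)C)cc2c(c1O[Si](C)(C)C(C)(C)C)C(=O)C[C@@H](c1ccc(O[Si](C)(C)C(C)(C)C)c(O[Si](C)(C)C(C)(C)C)c1)O2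
F4 | step 3 | (2S)-6-(bromomethyl)-5,7,3',4'-tetrakis(tert-butyldimethylsilyloxy)flavanone | BrCc1c(O[Si](C)(C)C(C)(C)C)cc2c(c1O[Si](C)(C)C(C)(C)C)C(=O)C[C@@H](c1ccc(O[Si](C)(C)C(C)(C)C)c(O[Si](C)(C)C(C)(C)C)c1)O2
F5 | step 3 | (2S)-6-[(2E)-3,7-dimethylocta-2,6-dien-1-yl]-5,7,3',4'-tetrakis(tert-butyldimethylsilyloxy)flavanone | CC(C)=CCC/C(C)=C/Cc1c(O[Si](C)(C)C(C)(C)C)cc2c(c1O[Si](C)(C)C(C)(C)C)C(=O)C[C@@H](c1ccc(O[Si](C)(C)C(C)(C)C)c(O[Si](C)(C)C(C)(C)C)c1)O2
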